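**Assumptions (one line each)**
- The target SMILES has no descriptor for its only stereo element, the C2–C2' biaryl axis. I take the target as the single (aS)-atropisomer and choose the catalyst enantiomer to match. If the natural product is (aR), use the enantiomeric catalyst.
- Reagents such as Tf2O, Pd and H2 are given in the conditions and are numbered only if they are substrates.

**Retrosynthesis**
1. Disconnect the C2–C2' biaryl axis by atroposelective oxidative homocoupling of the monomer, 5-isopropyl-3,8-dimethylnaphthalen-1-ol (**7**). This is the only stereo-defining step.
2. **7** comes from dehydrogenative aromatization of the 1-tetralone (**6**).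
3. **6** comes from intramolecular Friedel–Crafts acylation of the arylbutanoic acid (**5**). The only free ortho position is the one next to the ring methyl, so regiochemistry is forced.
4. **5** comes from Heck coupling of thymyl triflate (**2**) with 3-methylbut-3-enoic acid (**3**), then hydrogenation. Thymol (**1**) supplies the 2-iPr/5-Me arene (ring B) with the iPr-bearing carbon already adjacent to the future C4a.
5. Ring order: ring B is pre-formed in thymol; ring A closes in step 4; the biaryl axis forms last.

**Forward route**

Step 1
Reactants: **1** thymol (2-isopropyl-5-methylphenol)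
Product: **2** 2-isopropyl-5-methylphenyl triflate
Conditions: Tf2O, pyridine, CH2Cl2, 0 °C → rt
Reagents that add atoms: triflic anhydride, O=S(=O)(C(F)(F)F)OS(=O)(=O)C(F)(F)F
Why: O-sulfonylation (triflation) turns the phenol into a Pd-active leaving group. No stereocenter is involved.

Step 2
Reactants: **2** thymyl triflate; **3** 3-methylbut-3-enoic acid
Product: **4** 4-(2-isopropyl-5-methylphenyl)-3-methylbut-3-enoic acid (mainly the E-styrenyl isomer; minor double-bond isomers are carried on as a mixture)
Conditions: Pd(OAc)2 (5 mol%), dppf, i-Pr2NEt, DMF, 100 °C
Reagents that add atoms: none (the alkene partner is numbered reactant **3**)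
Why: Heck arylation of a 1,1-disubstituted alkene puts the aryl group on the terminal CH2. All alkene isomers converge in the next step, so no stereochemistry needs controlling here.

Step 3
Reactants: **4** unsaturated acid(s)
Product: **5** 4-(2-isopropyl-5-methylphenyl)-3-methylbutanoic acid (racemic at C3)
Conditions: H2 (1–3 atm), 10% Pd/C, EtOAc, rt
Reagents that add atoms: none
Why: Catalytic alkene hydrogenation merges the isomers into one saturated acid. The new C3 stereocenter is racemic and is destroyed by aromatization in step 5, so it does not matter.

Step 4
Reactants: **5** acid
Product: **6** 5-isopropyl-3,8-dimethyl-3,4-dihydronaphthalen-1(2H)-one (racemic)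
Conditions: Eaton's reagent (P2O5/MsOH), 45 °C, 2 h
Reagents that add atoms: none (water is lost)
Why: Intramolecular Friedel–Crafts acylation. The iPr-blocked ortho site leaves only the position ortho to the methyl, which is activated by it. This is the same pattern as the known 5,8-dimethyl-1-tetralone Haworth closure.

Step 5
Reactants: **6** tetralone
Product: **7** 5-isopropyl-3,8-dimethylnaphthalen-1-ol
Conditions: 10% Pd/C, diphenyl ether, reflux (~240 °C), N2 with open vent, 3 h
Reagents that add atoms: none (loses 2 H2)
Why: Pd-catalyzed dehydrogenative aromatization; the 1(2H)-naphthalenone tautomerizes to the naphthol. The C3 stereocenter is destroyed here.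

Step 6
Reactants: **7** naphthol (2 equiv)
Product: **8** Parviflorene H, (aS)-3,3',8,8'-tetramethyl-5,5'-diisopropyl-[2,2'-binaphthalene]-1,1'-diol
Conditions: chiral oxovanadium(V) Schiff-base catalyst (10 mol%), O2 (1 atm), CH2Cl2 or toluene, 25–40 °C
Reagents that add atoms: none (O2 is only the terminal oxidant; the product is 2 × **7** minus 2 H)
Why: Biomimetic oxidative phenol coupling. C4 is blocked by the peri-iPr and the 3-Me, so C2 coupling is favored. The chiral V-bound naphthoxy radical/phenol pair sets the axis (Ar–Ar bond formation with catalyst control). The axis is the only stereoelement of the target, and the product is configurationally stable enough to isolate.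

**Final checks (done)**
- The final structure has two naphthalenes, each with 1-OH, 2-aryl, 3-Me, 5-iPr and 8-Me. This matches the target SMILES and C30H34O2 (2 × C15H18O − 2 H).
- Atom balance for steps 1–6 was verified: C10H14O → C11H13F3O3S → C15H20O2 → C15H22O2 → C15H20O → C15H18O → C30H34O2.
- Each functional group survives: triflate survives until the Heck step; the arene, iPr and Me groups survive the hydrogenation, Eaton's reagent and Pd/C steps.
- The only stereocenter in the target is the axis, set in step 6. The transient C3 center is racemic and removed in step 5.

**Compound list**

| No. | Name | SMILES | Role |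
|---|---|---|---|
| 1 | Thymol | Cc1ccc(C(C)C)c(O)c1 | starting material |
| 2 | 2-Isopropyl-5-methylphenyl triflate | Cc1ccc(C(C)C)c(OS(=O)(=O)C(F)(F)F)c1 | intermediate |
| 3 | 3-Methylbut-3-enoic acid | C=C(C)CC(=O)O | starting material |
| 4 | (E)-4-(2-isopropyl-5-methylphenyl)-3-methylbut-3-enoic acid | Cc1ccc(C(C)C)c(c1)/C=C(/CC(=O)O)C | intermediate |
| 5 | 4-(2-isopropyl-5-methylphenyl)-3-methylbutanoic acid (racemic) | Cc1ccc(C(C)C)c(CC(C)CC(=O)O)c1 | intermediate |
| 6 | 5-Isopropyl-3,8-dimethyl-1-tetralone (racemic) | O=C1CC(C)Cc2c(C(C)C)ccc(C)c12 | intermediate |
| 7 | 5-Isopropyl-3,8-dimethylnaphthalen-1-ol | Cc1cc2c(C(C)C)ccc(C)c2c(O)c1 | intermediate |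
| 8 | Parviflorene H, (aS)-atropisomer (axis not encoded in SMILES) | Cc1cc2c(C(C)C)ccc(C)c2c(O)c1-c1c(C)cc2c(C(C)C)ccc(C)c2c1O | target |

**Total steps:** 6. **Longest linear sequence:** 6 (thymol → **2** → **4** → **5** → **6** → **7** → **8**).

**Three steps most likely to fail**
1. **Step 6 (oxidative coupling).** Risks are C4/C2 regioselectivity, O-coupling or quinone formation, and low ee for this hindered, tetra-ortho-substituted axis.
   - Fallback: make racemic **8** by a different route. Convert **7** to its O-carbamate, ortho-lithiate at C2, and dimerize with CuCl2. Then cleave the carbamates and resolve by chiral HPLC or by diastereomeric bis-camphanates.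
2. **Step 2 (Heck).** Alkene isomer mixtures, or poor reactivity with the ortho-substituted triflate.
   - Fallback: hydroborate methyl 3-methylbut-3-enoate with 9-BBN and run a B-alkyl Suzuki coupling with **2**. Then saponify to reach **5** directly.
3. **Step 5 (dehydrogenation).** Pd/C at high temperature can give disproportionation (tetralol/tetralin by-products) and iPr loss.
   - Fallback: stepwise α-bromination with CuBr2, then elimination with LiBr/Li2CO3 in DMF. The resulting naphthalen-1(4H)-one tautomerizes to **7**.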